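All constants belong to no real substance, and the outcome is calculated.

A percent of product carries no clock, so two flasks that read alike may stand in quite different states.

    partner + protic impurity → quenched reagent (k1 = 3.85 L mol⁻¹ s⁻¹, Ea1 = 61.0 kJ mol⁻¹)
    open intermediate + capture agent → trapped intermediate (k2 = 1.43 L mol⁻¹ s⁻¹, Ea2 = 61.0 kJ mol⁻¹)
    open intermediate ⇌ product + by-product (K3 = 0.73 M, k3 = 0.0725 s⁻¹, Ea3 = 97.0 kJ mol⁻¹, ΔH3 = −77.0 kJ mol⁻¹)
    starting material + partner ⇌ open intermediate (K4 = 40 L mol⁻¹, k4 = 3.01 L mol⁻¹ s⁻¹, Ea4 = 57.0 kJ mol⁻¹, ΔH4 = −42.0 kJ mol⁻¹)
    (constants at 60 °C)

| setting | Sunday's | Monday's | Friday's | Saturday's |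
|---|---|---|---|---|
| starting material | 20 mM | 20 mM | 20 mM | 20 mM |
| partner | 16.0 mM | 16.0 mM | 16.0 mM | 16.0 mM |
| capture agent | 6.00 mM | 6.00 mM | 6.00 mM | 6.00 mM |
| protic impurity | 6.00 mM | 6.00 mM | 6.00 mM | 6.00 mM |
| time | 12 s | 12 s | 12 s | 12 s |
| remark | at 60 °C until 6.0 s, from then on at 120 °C |  |  |  |
| temperature |  | 90 °C | 60 °C | 120 °C |

- the list of constants is for 60 °C, to be carried to other temperatures by the activation energies and enthalpies

* which flask leads in amount of product, in percent of the starting material charged ("all alike" within 1.5 percentage points) (Sunday's / Monday's / Friday's / Saturday's / all alike)
* how much product is there at the end, in percent of the starting material charged: Sunday's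
* how much product is there at the end, in percent of the starting material charged: Monday's
* how much product is there at the end, in percent of the starting material charged: Friday's
* how much product is there at the end, in percent of the starting material charged: Saturday's

I compare Friday's at 60 °C with Saturday's at 120 °C, which have the same charge. The quantity I carry is the ceiling constant C, the product of the equilibrium constants of the two reversible steps, taken to the flask's temperature. When both steps stand at equilibrium, C equals [product][by-product] over [starting material][partner]. It is 29.2 at 60 °C, but at 120 °C the ceiling constant is 0.0415.

In Saturday's the first step relaxes in about 0.399 s, the closing step turns over in 0.0659 s, and the impurity has a half-life near 0.391 s, each short against 12 s. Capture of an open intermediate takes about 4.04 s, longer than the first step, and I leave it out of this sum, so the figure below is an estimate for the other steps. So I take 6.00 mM off the partner, call the product X, set the by-product equal to it, and solve X times X = C(starting material − X)(remaining partner − X). That gives 2.36 mM, or 11.8%. Sunday's spends its last 6.00 s at the same heat, long against the first step, so I give it the same figure.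

For Friday's the same sum gives a ceiling of 9.69 mM, but the clock comes first. Reckoned from the charge, the open intermediate rises toward a steady level with rate constant λ = 0.256 s⁻¹, and product grows as the closing step's constant times the area under that rise. That gives 2.26 mM, or 11.3%, which is less than the ceiling. So Friday's is under kinetic control and Saturday's under thermodynamic control, with nearly the same figure.

Between them, at 90 °C, C is 0.840 and the first step relaxes in 1.69 s, shorter than the 12 s allowed. With 6.00 mM again taken off the partner, the ceiling for Monday's is 6.41 mM, or 32.0%. I use that as my estimate for Monday's without having shown that the flask arrives there, and I commit to Monday's.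

The forecast also names Monday's, with 10.7% for Sunday's, 30.5% for Monday's, 10% for Friday's and 10.3% for Saturday's. For the hot end it says “reverses strongly, so equilibrium is reached within a second”. Its Saturday's figure is lower than mine.

The flasks give Monday's in the lead, with 10.7% for Sunday's, 30.7% for Monday's, 9.83% for Friday's and 10.3% for Saturday's. Friday's, left until 120 s, reads 43.4%. Saturday's ends with 81.6% of its starting material and 39.5% of its partner, and with product equal to by-product, C turns these into 10.3%. The neighbour of Sunday's, charged with 80 mM of starting material, ends with 92% of that and 24% of its partner, so C gives 3.39 mM, and that flask holds 3.39 mM of product.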